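All constants are assumed; the result is computed.

The reagent is what to watch in this flask. It goes in by portions onto the starting material, and here is what you take over:

starting material 0.64 M; reagent 0.672 M (in portions, 3); time 15 h; the portions of reagent follow each other after 6.0 min, the first at the start

    2 reagent → side product (k1 = 0.224 /M/min)
    reagent + target → over-reaction product (k2 = 0.0143 /M/min)
    starting material + reagent → target (k3 = 0.301 /M/min)
    target ⇌ isomer of the product (K4 = 7.9, k4 = 0.354 /min)

1. the state of affairs at 15 h: stopped, and by what, or still going (it is still moving / the reagent has run out first / forward and back rates have come level / all of the starting material has reacted)
2. how much of the starting material has reacted by 15 h
3. how much target there is at 15 h, in percent of the starting material charged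
4. how much isomer of the product there is at 15 h, in percent of the starting material charged

- two of one species on the left: rate k times its square, two consumed each time
- the reaction counts as stopped when no species that holds the starting material changes by six tenths of a point or more over the second half of the time
- run time (flask): 15 h

Each portion of reagent has three ways to go: to the starting material, giving target; to itself, two at each turn, giving side product; or to target, giving over-reaction product. The constant of that last way, 0.0143 /M/min, is much smaller than the 0.301 /M/min of the productive step, so I set it aside and weigh the other two. So I count reagent turnovers with one figure. Take twice the self-reaction constant times one portion, and divide by the productive constant times the starting material charged. That gives w = 0.521, the waste ratio: reagent lost to itself per reagent reaching starting material, as the first portion lands. Within a portion, falling reagent lowers w; from portion to portion, falling starting material raises it. I assume these roughly cancel and keep w for the whole run.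

The charge then delivers 0.442 M to the starting material, which is less than the 0.64 M present. That means 69.0% conversion, with reagent as the limiting reagent. The half-life of starting material at whole charge, 0.057 h, is much shorter than the 15 h run, so when you come I expect this flask to have stopped, with about 31.0% of its starting material unreacted. Don't extend the run to chase that remainder: by my count reagent stops this flask, and time adds none.

The forecast says the reagent has run out first, with 68% conversion and 7.5% target. For the isomer of the product it gives 59.7%. Its ground: “it is gone within a few hours and conversion stalls near two thirds”.

This flask gives the reagent has run out first, with 68.3% conversion and 7.62% target. The isomer of the product stands at 60.2%. At 15.0 h its reagent stands at 0% of charge, less than the 32% of starting material. Its 0.116 M of side product took twice that in reagent, which is 0.531 per reagent that reached starting material, against w of 0.521. The neighbour charged with 0.27 M of reagent has w = 0.209, which counts out to 34.9% conversion; that flask reaches 35.7%.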